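**Plan**

- Atom labels: the oxepine ring is O1, C2 (quaternary), C3, C4, C5=C6, C7. Ca is the CH2 between C2 and the aryl ketone carbon Cb.
- Retrosynthetic cuts, in order: the allylic C–O bond of the coumarate, the Cb–aryl bond, the ring alkene C5=C6, the ether bond O1–C7 and the CH2–CH2 bond of the side chain. Cb and C5 are then rejoined as a cyclohexene alkene, and C2–Ca and C3–C4 are cut last.
- Enabling feature: C2 bears O1, the carboxyl carbon and two methylene arms of unequal length (Ca–Cb and C3–C4–C5). It is therefore C1 of a 1-oxycyclohex-3-ene-1-carbaldehyde whose alkene carbons are Cb and C5, the Diels–Alder adduct of buta-1,3-diene and a 2-(acyloxy)acrolein.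
- Forward: the sacrificial carbocycle is made first and opened by ozonolysis. The tertiary hydroxyl then holds C5 as a five-membered lactol while Cb is oxidised. The oxepine, the only ring of the target, arises late by O1–C7 etherification and ring-closing metathesis at C5=C6; aryl ketone and coumarate follow.
- Stereochemistry: C2 (R) comes from the catalyst-controlled enantioface of the iminium ion in the cycloaddition and has no α-hydrogen to lose. The side-chain E alkene comes from E-selective SeO2 oxidation, the ring alkene geometry from the ring, and the coumarate E alkene from the commercial acid.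

Key step: step 3

Assumption: the (R)-configured 1,1'-binaphthyl-2,2'-diammonium salt is taken to expose the iminium face that leads to the (R)-cycloadduct; if the sense proves opposite, the (S)-diamine is used with no other change.

**Route**

Step 1
Reactants: 1 2,2-dimethyl-1,3-dioxan-5-one; 2 benzoyl chloride
Product: 4 2,2-dimethyl-4H-1,3-dioxin-5-yl benzoate, via potassium enolate 3 (not isolated)
Conditions: KN(SiMe3)2 (1.05 equiv), THF, −78 °C; then 2, −78 → 0 °C
Reagents that add atoms: none
Why: The potassium enolate of the α,α'-dioxygenated ketone should be acylated on oxygen by the hard acyl chloride (enolate O-acylation), giving the enol ester that carries the latent acrolein.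

Step 2
Reactants: 4 2,2-dimethyl-4H-1,3-dioxin-5-yl benzoate
Product: 5 3-oxoprop-1-en-2-yl benzoate (2-(benzoyloxy)acrolein)
Conditions: toluene, 110 °C; concentrated and used at once
Reagents that add atoms: none
Why: Thermal retro-hetero-Diels–Alder reaction of the 4H-1,3-dioxin expels acetone and should leave the 2-(acyloxy)acrolein, which is used without storage because it polymerises easily.

Step 3
Reactants: 5 3-oxoprop-1-en-2-yl benzoate; 6 buta-1,3-diene
Product: 7 (1R)-1-formylcyclohex-3-en-1-yl benzoate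
Conditions: (R)-1,1'-binaphthyl-2,2'-diamine (10 mol %), HN(SO2CF3)2 (19 mol %), 6 (5 equiv), EtCN, −40 → −20 °C, sealed vessel
Reagents that add atoms: none
Why: One primary ammonium group of the catalyst condenses with the aldehyde of 5 to an iminium ion, while the second N–H is expected to hydrogen-bond to the benzoyloxy carbonyl and fix the iminium geometry so that the binaphthyl wall covers one face. Butadiene then adds to the open face in a concerted suprafacial [4+2] cycloaddition; the closest known reaction type is the ammonium-salt-catalysed enantioselective Diels–Alder reaction of α-(acyloxy)acroleins with dienes. The two new σ-bonds are C2–Ca and C3–C4, and the only ring that closes is the six-membered carbocycle C2–Ca–Cb=C5–C4–C3, formed in one cycloaddition event and not by a stepwise cyclisation; it is not a ring of the target and is cleaved in step 7. The C2 stereocentre is set by catalyst control of the dienophile enantioface. Because the diene is symmetric and unsubstituted, no regiochemical or endo/exo question arises, so enantioface selectivity is the only requirement, and the α-acyloxy group secures it by offering the second binding point. The α-oxygen also raises the dienophile reactivity enough for the unactivated diene.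

Step 4
Reactants: 7 (1R)-1-formylcyclohex-3-en-1-yl benzoate
Product: 8 (1R)-1-(benzoyloxy)cyclohex-3-ene-1-carboxylic acid
Conditions: NaClO2, NaH2PO4, 2-methylbut-2-ene, t-BuOH/H2O, 0 °C → rt
Reagents that add atoms: sodium chlorite, [Na+].[O-]Cl=O
Why: Pinnick oxidation should convert the hindered α-acyloxy aldehyde into the acid without touching the ring alkene, hypochlorite being trapped by 2-methylbut-2-ene; the quaternary centre cannot epimerise.

Step 5
Reactants: 8 (1R)-1-(benzoyloxy)cyclohex-3-ene-1-carboxylic acid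
Product: 9 tert-butyl (1R)-1-(benzoyloxy)cyclohex-3-ene-1-carboxylate
Conditions: Cl3CC(=NH)Ot-Bu (2 equiv), CH2Cl2/cyclohexane, rt
Reagents that add atoms: tert-butyl 2,2,2-trichloroacetimidate, CC(C)(C)OC(=N)C(Cl)(Cl)Cl
Why: Acid-self-catalysed esterification with the trichloroacetimidate (tert-butyl transfer) gives the ester that must later resist methoxide, ylide, NaH and aryllithium and fall only to acid.

Step 6
Reactants: 9 tert-butyl (1R)-1-(benzoyloxy)cyclohex-3-ene-1-carboxylate
Product: 10 tert-butyl (1R)-1-hydroxycyclohex-3-ene-1-carboxylate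
Conditions: K2CO3 (0.3 equiv), MeOH, 0 °C → rt
Reagents that add atoms: none
Why: Base-catalysed transesterification (methanolysis) should remove the benzoate, which is activated by the neighbouring ester, while the tert-butyl ester is too hindered to exchange.

Step 7
Reactants: 10 tert-butyl (1R)-1-hydroxycyclohex-3-ene-1-carboxylate
Product: 13 tert-butyl (2R)-5-hydroxy-2-(2-oxoethyl)oxolane-2-carboxylate (lactol; both C5 epimers), via secondary ozonide 11 (not isolated), via open hydroxy dialdehyde 12 (not isolated)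
Conditions: O3, CH2Cl2, −78 °C; then PPh3, −78 °C → rt; crude used at once
Reagents that add atoms: ozone, [O-][O+]=O
Why: Ozonolysis with reductive work-up cleaves Cb=C5, and the free tertiary hydroxyl should close on the C5 aldehyde as a five-membered lactol (O1, C2, C3, C4, C5), whereas closure on Cb would need a four-membered ring, so the two termini are differentiated.

Step 8
Reactants: 13 tert-butyl (2R)-5-hydroxy-2-(2-oxoethyl)oxolane-2-carboxylate
Product: 14 2-[(2R)-2-(tert-butoxycarbonyl)-5-hydroxyoxolan-2-yl]acetic acid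
Conditions: NaClO2 (1.5 equiv), NaH2PO4, 2-methylbut-2-ene, t-BuOH/H2O, 0 °C; work-up at pH 4–5
Reagents that add atoms: sodium chlorite, [Na+].[O-]Cl=O
Why: Pinnick oxidation should act on the free Cb aldehyde, since chlorous acid needs an open carbonyl group and the lactol is expected to stay closed under the buffered conditions.

Step 9
Reactants: 14 2-[(2R)-2-(tert-butoxycarbonyl)-5-hydroxyoxolan-2-yl]acetic acid
Product: 15 (3R)-3-(tert-butoxycarbonyl)-3-hydroxyhept-6-enoic acid
Conditions: Ph3PCH3Br (4 equiv), KOt-Bu (3.8 equiv), THF, 0 °C → rt; citric acid work-up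
Reagents that add atoms: methyltriphenylphosphonium bromide, C[P+](c1ccccc1)(c1ccccc1)c1ccccc1.[Br-]
Why: Wittig methylenation of a lactol: excess ylide deprotonates acid and lactol, the lactolate opens to the C5 aldehyde, which is methylenated, and the carboxylate is inert to the ylide.

Step 10
Reactants: 15 (3R)-3-(tert-butoxycarbonyl)-3-hydroxyhept-6-enoic acid
Product: 16 tert-butyl (2R)-2-hydroxy-2-{2-[methoxy(methyl)amino]-2-oxoethyl}hex-5-enoate
Conditions: MeNHOMe·HCl, EDC·HCl, HOBt, N-methylmorpholine, CH2Cl2, 0 °C → rt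
Reagents that add atoms: N,O-dimethylhydroxylamine hydrochloride, CNOC.Cl
Why: Carbodiimide-mediated amidation gives the Weinreb amide, which holds Cb at the acid level through the basic steps that follow; the hindered tertiary hydroxyl should not compete with the amine.

Step 11
Reactants: 17 1-chloro-3-methylbut-2-ene
Product: 18 (2E)-4-chloro-2-methylbut-2-en-1-ol
Conditions: SeO2 (0.2 equiv), t-BuOOH (2 equiv), CH2Cl2, 0 °C → rt
Reagents that add atoms: selenium dioxide, O=[Se]=O (catalytic oxygen carrier); tert-butyl hydroperoxide, CC(C)(C)OO (terminal oxygen source)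
Why: SeO2 allylic oxidation (ene reaction, then 2,3-sigmatropic shift) should hydroxylate the methyl group trans to the chloromethyl-bearing carbon and so set the E geometry of the side-chain alkene.

Step 12
Reactants: 18 (2E)-4-chloro-2-methylbut-2-en-1-ol
Product: 19 tert-butyl{[(2E)-4-chloro-2-methylbut-2-en-1-yl]oxy}dimethylsilane
Conditions: TBSCl, imidazole, CH2Cl2, 0 °C
Reagents that add atoms: tert-butyl(chloro)dimethylsilane, CC(C)(C)[Si](C)(C)Cl
Why: Silylation of the primary alcohol is fast at 0 °C, at which the allylic chloride should not alkylate imidazole.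

Step 13
Reactants: 20 2-methylprop-2-en-1-ol; 19 tert-butyl{[(2E)-4-chloro-2-methylbut-2-en-1-yl]oxy}dimethylsilane
Product: 22 (5E)-7-[(tert-butyldimethylsilyl)oxy]-6-methyl-2-methylidenehept-5-en-1-ol, via dilithiated methallyl alcohol 21 (not isolated)
Conditions: 20 (1.5 equiv), n-BuLi (3.1 equiv), TMEDA, Et2O, 0 °C → rt; then 19, THF, −78 → 0 °C
Reagents that add atoms: none
Why: The C,O-dianion of methallyl alcohol, a 2-substituted allyl anion with equivalent termini, should be alkylated on carbon by the primary allylic chloride (SN2), joining the two halves of the side chain without touching the E alkene.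

Step 14
Reactants: 22 (5E)-7-[(tert-butyldimethylsilyl)oxy]-6-methyl-2-methylidenehept-5-en-1-ol
Product: 23 {[(2E)-6-(bromomethyl)-2-methylhepta-2,6-dien-1-yl]oxy}(tert-butyl)dimethylsilane
Conditions: CBr4, PPh3, CH2Cl2, 0 °C
Reagents that add atoms: tetrabromomethane, BrC(Br)(Br)Br
Why: Appel bromination converts the primary allylic alcohol into the bromide under neutral conditions that spare the silyl ether.

Step 15
Reactants: 16 tert-butyl (2R)-2-hydroxy-2-{2-[methoxy(methyl)amino]-2-oxoethyl}hex-5-enoate; 23 {[(2E)-6-(bromomethyl)-2-methylhepta-2,6-dien-1-yl]oxy}(tert-butyl)dimethylsilane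
Product: 24 tert-butyl (2R)-2-({(5E)-7-[(tert-butyldimethylsilyl)oxy]-6-methyl-2-methylidenehept-5-en-1-yl}oxy)-2-{2-[methoxy(methyl)amino]-2-oxoethyl}hex-5-enoate
Conditions: NaH (1.2 equiv), 23 (1.4 equiv), n-Bu4NI (cat.), DMF, 0 °C → rt
Reagents that add atoms: none
Why: Williamson etherification: the tertiary α-hydroxy ester is the most acidic site, and its alkoxide should displace the reactive allylic bromide to form O1–C7; Cb is an amide at this stage, so retro-aldol cleavage has no good leaving enolate.

Step 16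
Reactants: 24 tert-butyl (2R)-2-({(5E)-7-[(tert-butyldimethylsilyl)oxy]-6-methyl-2-methylidenehept-5-en-1-yl}oxy)-2-{2-[methoxy(methyl)amino]-2-oxoethyl}hex-5-enoate
Product: 25 tert-butyl (2R)-6-{(3E)-5-[(tert-butyldimethylsilyl)oxy]-4-methylpent-3-en-1-yl}-2-{2-[methoxy(methyl)amino]-2-oxoethyl}-2,3,4,7-tetrahydrooxepine-2-carboxylate
Conditions: second-generation Grubbs catalyst (H2IMes)(PCy3)Cl2Ru=CHPh (5 mol %), CH2Cl2 (0.005 M), 40 °C
Reagents that add atoms: none
Why: Ring-closing metathesis between the monosubstituted and the 1,1-disubstituted alkene should close the seven-membered oxepine at C5=C6 with loss of ethene; the ring enforces the cis relation of C4 and C7, and the trisubstituted side-chain alkene is expected to stay a spectator.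

Step 17
Reactants: 26 2-bromobenzene-1,4-diol
Product: 27 2-bromo-1,4-bis(methoxymethoxy)benzene
Conditions: MeOCH2Cl (2.5 equiv), i-Pr2NEt (3 equiv), CH2Cl2, 0 °C → rt
Reagents that add atoms: chloromethyl methyl ether, COCCl
Why: O-Alkylation of both phenols gives acetal ethers that tolerate and chelate the neighbouring aryllithium and are removed by acid at the end.

Step 18
Reactants: 27 2-bromo-1,4-bis(methoxymethoxy)benzene; 25 tert-butyl (2R)-6-{(3E)-5-[(tert-butyldimethylsilyl)oxy]-4-methylpent-3-en-1-yl}-2-{2-[methoxy(methyl)amino]-2-oxoethyl}-2,3,4,7-tetrahydrooxepine-2-carboxylate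
Product: 30 tert-butyl (2R)-2-{2-[2,5-bis(methoxymethoxy)phenyl]-2-oxoethyl}-6-{(3E)-5-[(tert-butyldimethylsilyl)oxy]-4-methylpent-3-en-1-yl}-2,3,4,7-tetrahydrooxepine-2-carboxylate, via aryllithium 28 (not isolated), via chelated lithium hemiaminal 29 (not isolated)
Conditions: 27 (1.6 equiv), n-BuLi (1.5 equiv), THF, −78 °C; then 25, −78 °C; aq NH4Cl
Reagents that add atoms: none
Why: Bromine–lithium exchange gives the aryllithium, which adds to the Weinreb amide to a chelated tetrahedral intermediate that collapses to the aryl ketone only on work-up (Weinreb ketone synthesis), so over-addition and attack on the hindered tert-butyl ester should not occur.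

Step 19
Reactants: 30 tert-butyl (2R)-2-{2-[2,5-bis(methoxymethoxy)phenyl]-2-oxoethyl}-6-{(3E)-5-[(tert-butyldimethylsilyl)oxy]-4-methylpent-3-en-1-yl}-2,3,4,7-tetrahydrooxepine-2-carboxylate
Product: 31 tert-butyl (2R)-2-{2-[2,5-bis(methoxymethoxy)phenyl]-2-oxoethyl}-6-[(3E)-5-hydroxy-4-methylpent-3-en-1-yl]-2,3,4,7-tetrahydrooxepine-2-carboxylate
Conditions: HF·pyridine, pyridine, THF, 0 °C → rt
Reagents that add atoms: none
Why: Buffered fluoride desilylation should free the primary allylic alcohol without β-elimination of the β-alkoxy ketone and without loss of the acetal ethers or the tert-butyl ester.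

Step 20
Reactants: 31 tert-butyl (2R)-2-{2-[2,5-bis(methoxymethoxy)phenyl]-2-oxoethyl}-6-[(3E)-5-hydroxy-4-methylpent-3-en-1-yl]-2,3,4,7-tetrahydrooxepine-2-carboxylate; 32 (2E)-3-(4-hydroxyphenyl)prop-2-enoic acid (p-coumaric acid)
Product: 33 tert-butyl (2R)-2-{2-[2,5-bis(methoxymethoxy)phenyl]-2-oxoethyl}-6-[(3E)-5-{[(2E)-3-(4-hydroxyphenyl)prop-2-enoyl]oxy}-4-methylpent-3-en-1-yl]-2,3,4,7-tetrahydrooxepine-2-carboxylate
Conditions: 32 (1.2 equiv), PPh3, diisopropyl azodicarboxylate, THF, 0 °C → rt
Reagents that add atoms: none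
Why: Mitsunobu esterification: the carboxylic acid, far more acidic than the phenol, should be the nucleophile that displaces the activated primary allylic alcohol (SN2), so the coumarate is installed without phenol protection and with its E alkene intact.

Step 21
Reactants: 33 tert-butyl (2R)-2-{2-[2,5-bis(methoxymethoxy)phenyl]-2-oxoethyl}-6-[(3E)-5-{[(2E)-3-(4-hydroxyphenyl)prop-2-enoyl]oxy}-4-methylpent-3-en-1-yl]-2,3,4,7-tetrahydrooxepine-2-carboxylate
Product: 34 (2R)-2-[2-(2,5-dihydroxyphenyl)-2-oxoethyl]-6-[(3E)-5-{[(2E)-3-(4-hydroxyphenyl)prop-2-enoyl]oxy}-4-methylpent-3-en-1-yl]-2,3,4,7-tetrahydrooxepine-2-carboxylic acid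
Conditions: CF3CO2H/CH2Cl2 (1:4), H2O (5 equiv), 0 °C → rt
Reagents that add atoms: none
Why: Acidolysis should remove the tert-butyl ester and both methoxymethyl ethers in one operation, while the primary allylic ester and the ring allylic ether are not expected to ionise and C2 has no pathway to epimerise.

**Compound list**

1 | 2,2-dimethyl-1,3-dioxan-5-one | CC1(C)OCC(=O)CO1 | starting material
2 | benzoyl chloride | O=C(Cl)c1ccccc1 | starting material
3 | potassium 2,2-dimethyl-4H-1,3-dioxin-5-olate | CC1(C)OCC(=CO1)[O-].[K+] | intermediate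
4 | 2,2-dimethyl-4H-1,3-dioxin-5-yl benzoate | CC1(C)OCC(=CO1)OC(=O)c1ccccc1 | intermediate
5 | 3-oxoprop-1-en-2-yl benzoate | C=C(C=O)OC(=O)c1ccccc1 | intermediate
6 | buta-1,3-diene | C=CC=C | starting material
7 | (1R)-1-formylcyclohex-3-en-1-yl benzoate | C1=CCC[C@@](C1)(C=O)OC(=O)c1ccccc1 | intermediate
8 | (1R)-1-(benzoyloxy)cyclohex-3-ene-1-carboxylic acid | C1=CCC[C@@](C1)(C(=O)O)OC(=O)c1ccccc1 | intermediate
9 | tert-butyl (1R)-1-(benzoyloxy)cyclohex-3-ene-1-carboxylate | C1=CCC[C@@](C1)(C(=O)OC(C)(C)C)OC(=O)c1ccccc1 | intermediate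
10 | tert-butyl (1R)-1-hydroxycyclohex-3-ene-1-carboxylate | C1=CCC[C@@](C1)(C(=O)OC(C)(C)C)O | intermediate
11 | tert-butyl (3R)-3-hydroxy-7,8,9-trioxabicyclo[4.2.1]nonane-3-carboxylate (secondary ozonide) | O1C2CC[C@@](CC1OO2)(C(=O)OC(C)(C)C)O | intermediate
12 | tert-butyl (2R)-2-hydroxy-5-oxo-2-(2-oxoethyl)pentanoate | O=CCC[C@@](CC=O)(C(=O)OC(C)(C)C)O | intermediate
13 | tert-butyl (2R)-5-hydroxy-2-(2-oxoethyl)oxolane-2-carboxylate (both C5 epimers) | OC1CC[C@@](CC=O)(C(=O)OC(C)(C)C)O1 | intermediate
14 | 2-[(2R)-2-(tert-butoxycarbonyl)-5-hydroxyoxolan-2-yl]acetic acid (both C5 epimers) | OC1CC[C@@](CC(=O)O)(C(=O)OC(C)(C)C)O1 | intermediate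
15 | (3R)-3-(tert-butoxycarbonyl)-3-hydroxyhept-6-enoic acid | C=CCC[C@@](CC(=O)O)(C(=O)OC(C)(C)C)O | intermediate
16 | tert-butyl (2R)-2-hydroxy-2-{2-[methoxy(methyl)amino]-2-oxoethyl}hex-5-enoate | C=CCC[C@@](CC(=O)N(C)OC)(C(=O)OC(C)(C)C)O | intermediate
17 | 1-chloro-3-methylbut-2-ene | CC(C)=CCCl | starting material
18 | (2E)-4-chloro-2-methylbut-2-en-1-ol | C/C(=C\CCl)CO | intermediate
19 | tert-butyl{[(2E)-4-chloro-2-methylbut-2-en-1-yl]oxy}dimethylsilane | C/C(=C\CCl)CO[Si](C)(C)C(C)(C)C | intermediate
20 | 2-methylprop-2-en-1-ol | CC(=C)CO | starting material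
21 | lithium 2-(lithiomethyl)prop-2-en-1-olate | [Li]CC(=C)CO[Li] | intermediate
22 | (5E)-7-[(tert-butyldimethylsilyl)oxy]-6-methyl-2-methylidenehept-5-en-1-ol | C/C(=C\CCC(=C)CO)CO[Si](C)(C)C(C)(C)C | intermediate
23 | {[(2E)-6-(bromomethyl)-2-methylhepta-2,6-dien-1-yl]oxy}(tert-butyl)dimethylsilane | C/C(=C\CCC(=C)CBr)CO[Si](C)(C)C(C)(C)C | intermediate
24 | tert-butyl (2R)-2-({(5E)-7-[(tert-butyldimethylsilyl)oxy]-6-methyl-2-methylidenehept-5-en-1-yl}oxy)-2-{2-[methoxy(methyl)amino]-2-oxoethyl}hex-5-enoate | C=CCC[C@@](CC(=O)N(C)OC)(C(=O)OC(C)(C)C)OCC(=C)CC/C=C(\C)CO[Si](C)(C)C(C)(C)C | intermediate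
25 | tert-butyl (2R)-6-{(3E)-5-[(tert-butyldimethylsilyl)oxy]-4-methylpent-3-en-1-yl}-2-{2-[methoxy(methyl)amino]-2-oxoethyl}-2,3,4,7-tetrahydrooxepine-2-carboxylate | C/C(=C\CCC1=CCC[C@@](CC(=O)N(C)OC)(C(=O)OC(C)(C)C)OC1)CO[Si](C)(C)C(C)(C)C | intermediate
26 | 2-bromobenzene-1,4-diol | Oc1ccc(O)c(Br)c1 | starting material
27 | 2-bromo-1,4-bis(methoxymethoxy)benzene | COCOc1ccc(OCOC)c(Br)c1 | intermediate
28 | [2,5-bis(methoxymethoxy)phenyl]lithium | COCOc1ccc(OCOC)c([Li])c1 | intermediate
29 | lithium alkoxide of the N-methoxy-N-methyl hemiaminal at Cb (adduct of 28 to 25; Cb configuration undefined) | C/C(=C\CCC1=CCC[C@@](CC(O[Li])(N(C)OC)c2cc(OCOC)ccc2OCOC)(C(=O)OC(C)(C)C)OC1)CO[Si](C)(C)C(C)(C)C | intermediate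
30 | tert-butyl (2R)-2-{2-[2,5-bis(methoxymethoxy)phenyl]-2-oxoethyl}-6-{(3E)-5-[(tert-butyldimethylsilyl)oxy]-4-methylpent-3-en-1-yl}-2,3,4,7-tetrahydrooxepine-2-carboxylate | C/C(=C\CCC1=CCC[C@@](CC(=O)c2cc(OCOC)ccc2OCOC)(C(=O)OC(C)(C)C)OC1)CO[Si](C)(C)C(C)(C)C | intermediate
31 | tert-butyl (2R)-2-{2-[2,5-bis(methoxymethoxy)phenyl]-2-oxoethyl}-6-[(3E)-5-hydroxy-4-methylpent-3-en-1-yl]-2,3,4,7-tetrahydrooxepine-2-carboxylate | C/C(=C\CCC1=CCC[C@@](CC(=O)c2cc(OCOC)ccc2OCOC)(C(=O)OC(C)(C)C)OC1)CO | intermediate
32 | (2E)-3-(4-hydroxyphenyl)prop-2-enoic acid | OC(=O)/C=C/c1ccc(O)cc1 | starting material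
33 | tert-butyl (2R)-2-{2-[2,5-bis(methoxymethoxy)phenyl]-2-oxoethyl}-6-[(3E)-5-{[(2E)-3-(4-hydroxyphenyl)prop-2-enoyl]oxy}-4-methylpent-3-en-1-yl]-2,3,4,7-tetrahydrooxepine-2-carboxylate | C/C(=C\CCC1=CCC[C@@](CC(=O)c2cc(OCOC)ccc2OCOC)(C(=O)OC(C)(C)C)OC1)COC(=O)/C=C/c1ccc(O)cc1 | intermediate
34 | (2R)-2-[2-(2,5-dihydroxyphenyl)-2-oxoethyl]-6-[(3E)-5-{[(2E)-3-(4-hydroxyphenyl)prop-2-enoyl]oxy}-4-methylpent-3-en-1-yl]-2,3,4,7-tetrahydrooxepine-2-carboxylic acid | C/C(=C\CCC1=CCC[C@@](CC(=O)c2cc(O)ccc2O)(C(=O)O)OC1)COC(=O)/C=C/c1ccc(O)cc1 | target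

**Step count and risks**

Total step count: 21. Longest linear sequence: 16 steps (steps 1–10, 15, 16, 18–21).

Steps most likely to fail:

1. Step 3. The unactivated diene may add slowly, and at the temperature needed the uncatalysed background cycloaddition could erode enantioface selectivity. Fallback, setting out from 5: thermal cycloaddition with 6 (toluene, sealed tube, 90 °C) gives racemic 1-formylcyclohex-3-en-1-yl benzoate F1. Chlorite oxidation as in step 4 gives racemic 1-(benzoyloxy)cyclohex-3-ene-1-carboxylic acid F2. Classical resolution with 1-phenylethanamine (one enantiomer, whichever gives the less soluble salt with 8) and fractional crystallisation gives the 1-phenylethanaminium salt of the (1R)-acid F3. Acidification with dilute HCl frees 8, where the route is rejoined.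

2. Step 8. The lactol may open during the oxidation so that C5 is over-oxidised to the lactone, and the β-alkoxy aldehyde may lose the ring oxygen by β-elimination before it is oxidised. Fallback, setting out from 13: the lactol hydroxyl is silylated (TBSCl, imidazole, CH2Cl2, 0 °C) to tert-butyl (2R)-5-[(tert-butyldimethylsilyl)oxy]-2-(2-oxoethyl)oxolane-2-carboxylate F4, so that only one aldehyde-level carbon remains. The same chlorite oxidation gives 2-[(2R)-2-(tert-butoxycarbonyl)-5-[(tert-butyldimethylsilyl)oxy]oxolan-2-yl]acetic acid F5. Bu4NF/AcOH in THF at 0 °C removes the anomeric silyl group and returns the route at 14.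

3. Step 15. Etherification of the hindered tertiary alkoxide may be incomplete, with base-driven β-elimination through the amide enolate competing. Fallback, setting out from 22: acetylation (Ac2O, pyridine, CH2Cl2) gives (5E)-7-[(tert-butyldimethylsilyl)oxy]-6-methyl-2-methylidenehept-5-en-1-yl acetate F6. This is joined to 16 by palladium-catalysed allylic etherification of the zinc alkoxide (Et2Zn 0.55 equiv, Pd(OAc)2 5 mol % as source of zerovalent palladium, 2-(di-tert-butylphosphino)biphenyl, NH4OAc cat., THF, rt). The 2-substituted π-allyl has identical CH2 termini, so one regioisomer is expected, and the weakly basic zinc alkoxide should not trigger elimination. The route is rejoined at 24.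

**Further compounds**

F1 | step 3 | racemic 1-formylcyclohex-3-en-1-yl benzoate | O=CC1(OC(=O)c2ccccc2)CC=CCC1
F2 | step 3 | racemic 1-(benzoyloxy)cyclohex-3-ene-1-carboxylic acid | OC(=O)C1(OC(=O)c2ccccc2)CC=CCC1
F3 | step 3 | 1-phenylethanaminium (1R)-1-(benzoyloxy)cyclohex-3-ene-1-carboxylate (the structure does not show the hand of the amine) | C1=CCC[C@@](C1)(C(=O)[O-])OC(=O)c1ccccc1.CC([NH3+])c1ccccc1
F4 | step 8 | tert-butyl (2R)-5-[(tert-butyldimethylsilyl)oxy]-2-(2-oxoethyl)oxolane-2-carboxylate | CC(C)(C)[Si](C)(C)OC1CC[C@@](CC=O)(C(=O)OC(C)(C)C)O1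
F5 | step 8 | 2-[(2R)-2-(tert-butoxycarbonyl)-5-[(tert-butyldimethylsilyl)oxy]oxolan-2-yl]acetic acid | CC(C)(C)[Si](C)(C)OC1CC[C@@](CC(=O)O)(C(=O)OC(C)(C)C)O1
F6 | step 15 | (5E)-7-[(tert-butyldimethylsilyl)oxy]-6-methyl-2-methylidenehept-5-en-1-yl acetate | C/C(=C\CCC(=C)COC(C)=O)CO[Si](C)(C)C(C)(C)C
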